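The readings were generated by integration for substances that don't exist, noise included.

Slowness is the first thing Thursday's run shows: monomer in chains read 1.3% after 20.0 min and 20.0% after 50.0 min, in a feed that lasted 50 min.

- Thursday's: free monomer 0.10 M (fed, over 50 min); initiator 0.48 mol%; impurity 82 µM; run made earlier
- flask: free monomer 0.050 M (fed, over 50 min); initiator 0.48 mol%; impurity 82 µM; time 2.5 h

- Thursday's (time / min: monomer in chains / %, free monomer / %): 4.00: 0.4, 8.3; 8.00: 0.1, 15.9; 20.0: 1.3, 38.8; 50.0: 20.0, 79.4

(scatter of a reading: 0.5 percentage points)

- the average divides the monomer in chains by the number of chains begun, living and dead together
- reactions considered so far: free monomer + living end -> monomer in chains + living end; free monomer + initiator -> living end + monomer in chains; initiator + monomer in chains -> spent initiator A; initiator + impurity -> spent initiator B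
- the earlier runs do not show the number of chains; that part of a forecast is a guess
- percentages count the whole charge, also what has not yet gone in
- no earlier run changes the charge of initiator; that part of a forecast is a guess

* average number of monomer units in a chain (chains begun, living or dead) at 2.5 h
* part of the free monomer that has reacted at 2.5 h

Ben reads that slowness as initiator beginning chains late. So he expects the new flask to be still beginning chains at 2.5 h, with fewer chains than surviving initiator and each of them longer.

Ana counts turnovers instead. She assumes that impurity removes initiator one for one and that each surviving initiator begins one chain. The flask is charged with 240 µM of initiator against 82 µM of impurity, which leaves 158 µM. Half the monomer at the same loading halves the initiator but not the impurity, so the flask has fewer survivors than the 398 µM of Thursday's run.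

Her quantity is the turnover count, the whole charge of free monomer divided by the surviving initiator, which is the field's target degree of polymerisation. It comes to 316 for the flask, against 251 for Thursday's run. Her rule is that once the initiator is used, the average chain equals the reacted part times this count, or 3.16 units per percentage point. She bets on that holding at 2.5 h, which is 3.00 times the dosing time.

The forecast, on Ben's side, gives 300 units at 55% reacted, “with chains still building”.

The flask gives 146 units at 45.5% reacted, under this scheme:

    free monomer + living end → monomer in chains + living end, rate k1*[living end]*[free monomer] (k = 37.0 M⁻¹ min⁻¹)
    free monomer + initiator → living end + monomer in chains (k = 1.00 M⁻¹ min⁻¹)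
    initiator + monomer in chains → spent initiator A (k = 0.130 M⁻¹ min⁻¹)
    initiator + impurity → spent initiator B (k = 8000 M⁻¹ min⁻¹)

Ana's count times the reacted part makes 144 units, with initiator down to 0.42% of its charge at 2.50 h. Ben's view holds early in the flask: at 0.250 h, with 0.105% reacted, the average over chains begun was 3.12 units, ten times the 0.332 from the count. Left until 4.0 h, the neighbour flask reaches 67.6% reacted, where the count gives 214 units and the chains of that flask average 216 units.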